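## Retrosynthetic overview

1. Avoided: the biomimetic oxidative 8–5′ coupling of two ferulate/coniferyl units, which is the obvious first disconnection.
2. Key disconnection: the C2–C3 bond of the dihydrofuran, made by enantioselective Rh(II)-carbene insertion into the O-benzylic C–H of an aryl benzyl ether. This sets C2; C3 is then equilibrated to trans.
3. The diazo ester is put on the ring in one step by Pd-catalysed coupling of an aryl iodide with ethyl diazoacetate. The ether comes from 5-iodovanillin and O-TIPS-vanillyl alcohol.
4. Late stage: CHO → (E)-acrylic acid (Knoevenagel–Doebner), C3 ester → CH2OH with the acid masked as its lithium carboxylate, then desilylation.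
5. Ring order: both benzene rings are bought (vanillin, 5-iodovanillin); the only ring formed is the dihydrofuran, in step 5.

Assumption 1: the SMILES is read as the (2R,3S)-trans isomer (aryl and CH2OH on opposite faces), E-alkene, free acid and free phenol.

Assumption 2: Rh2(S-PTTL)4 is assigned as the catalyst enantiomer giving 2R, from my recollection of closely related aryl diazoacetate insertions; this must be confirmed on the first run, and if it gives 2S, Rh2(R-PTTL)4 is used with nothing else changed.

## Route

**Step 1**
Reactants: 1 vanillin; 2 triisopropylsilyl chloride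
Product: 3, 3-methoxy-4-(triisopropylsilyloxy)benzaldehyde
Conditions: TIPSCl, imidazole, DMF, rt
Reagents that add atoms: triisopropylsilyl chloride, CC(C)[Si](Cl)(C(C)C)C(C)C
Why: Phenol silylation (imidazole-catalysed substitution at Si); TIPS tolerates the amine bases, hydride, Pd and Rh used later and is removed by fluoride without touching the alkene or the benzylic ether.

**Step 2**
Reactants: 3
Product: 4, [3-methoxy-4-(triisopropylsilyloxy)phenyl]methanol
Conditions: NaBH4, MeOH, 0 °C
Reagents that add atoms: none
Why: Borohydride reduction of the aldehyde; the aryl TIPS ether is stable under these brief, cold conditions.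

**Step 3**
Reactants: 4; 5 5-iodovanillin (4-hydroxy-3-iodo-5-methoxybenzaldehyde)
Product: 6, 3-iodo-5-methoxy-4-{[3-methoxy-4-(triisopropylsilyloxy)phenyl]methoxy}benzaldehyde
Conditions: PPh3, DIAD, THF, 0 °C → rt
Reagents that add atoms: none
Why: Mitsunobu etherification; the acidic phenol of 5-iodovanillin (para-CHO) protonates the betaine cleanly, and the neutral conditions spare the aryl silyl ether that carbonate/phenoxide alkylation could cleave.

**Step 4**
Reactants: 6; 7 ethyl diazoacetate
Product: 8, ethyl 2-diazo-2-[5-formyl-3-methoxy-2-{[3-methoxy-4-(triisopropylsilyloxy)phenyl]methoxy}phenyl]acetate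
Conditions: Pd(PPh3)4 (10 mol%), Ag2CO3 (0.5 equiv), Et3N, toluene, rt, dark
Reagents that add atoms: ethyl diazoacetate, CCOC(=O)C=[N+]=[N-]
Why: Pd-catalysed cross-coupling of an aryl iodide with an acceptor diazo compound with retention of N2 (oxidative addition, Ag/amine-assisted C-palladation of the diazoacetate, reductive elimination), giving the donor/acceptor diazo ester in one step; the aldehyde and silyl ether are inert at rt.

**Step 5 (key step)**
Reactants: 8
Product: 9, ethyl (2R,3S)-5-formyl-7-methoxy-2-[3-methoxy-4-(triisopropylsilyloxy)phenyl]-2,3-dihydrobenzofuran-3-carboxylate (cis)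
Conditions: Rh2(S-PTTL)4 (2 mol%), toluene (0.02 M, slow addition of 8), 4 Å MS, −60 °C
Reagents that add atoms: none (N2 lost)
Why: Enantioselective intramolecular 1,5 C–H insertion of a Rh(II) donor/acceptor carbene into the O-benzylic CH2, which is activated by the ether oxygen and the electron-rich aryl; the chiral carboxylate catalyst selects one enantiotopic hydrogen and so sets C2 as R, with the cis (3S) ester as the kinetic diastereomer, and five-ring closure at high dilution outcompetes intermolecular reaction of the carbene with the aldehyde.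

**Step 6**
Reactants: 9
Product: 10, ethyl (2R,3R)-5-formyl-7-methoxy-2-[3-methoxy-4-(triisopropylsilyloxy)phenyl]-2,3-dihydrobenzofuran-3-carboxylate (trans)
Conditions: DBU (1 equiv), toluene, 40 °C
Reagents that add atoms: none
Why: Base-mediated epimerisation through the C3 ester enolate gives the thermodynamically favoured trans isomer, so C3 is set relative to the fixed C2; C2 is not acidic so ee is retained, ring-opening β-elimination is the stereoelectronically disfavoured reverse of a 5-endo-trig closure, and aprotic DBU keeps the aryl silyl ether on.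

**Step 7**
Reactants: 10; 11 malonic acid
Product: 12, (E)-3-[(2R,3R)-3-(ethoxycarbonyl)-7-methoxy-2-[3-methoxy-4-(triisopropylsilyloxy)phenyl]-2,3-dihydrobenzofuran-5-yl]prop-2-enoic acid
Conditions: malonic acid (3 equiv), piperidine (0.2 equiv), pyridine, 80 °C
Reagents that add atoms: malonic acid, OC(=O)CC(=O)O
Why: Knoevenagel–Doebner condensation with decarboxylation gives the (E)-cinnamic acid directly as the free acid; any C3 equilibration under these conditions returns the same trans isomer and C2 cannot epimerise while the phenol is silylated.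

**Step 8**
Reactants: 12
Product: 13, (E)-3-[(2R,3S)-3-(hydroxymethyl)-7-methoxy-2-[3-methoxy-4-(triisopropylsilyloxy)phenyl]-2,3-dihydrobenzofuran-5-yl]prop-2-enoic acid
Conditions: LiOt-Bu (1.0 equiv), THF, 0 °C; then LiBH4 (3 equiv), MeOH (3 equiv), 0 °C → rt; aq. citric acid work-up
Reagents that add atoms: none
Why: Chemoselective LiBH4 ester reduction, since a lithium carboxylate and its conjugated alkene are inert to LiBH4 while the ethyl ester is reduced; no bond to C3 is broken, and the descriptor changes from 3R to 3S only because the CIP priorities change.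

**Step 9**
Reactants: 13
Product: 14, target, (E)-3-[(2R,3S)-2-(4-hydroxy-3-methoxyphenyl)-3-(hydroxymethyl)-7-methoxy-2,3-dihydrobenzofuran-5-yl]prop-2-enoic acid
Conditions: TBAF (2.5 equiv), AcOH (2.5 equiv), THF, 0 °C → rt; work-up at pH 3–4
Reagents that add atoms: none
Why: Fluoride-mediated cleavage of the aryl silyl ether; buffering avoids a free phenoxide under strongly basic conditions, so no quinone-methide ring opening occurs and both stereocentres are untouched.

## Compound list

1 | vanillin | COc1cc(C=O)ccc1O | starting material
2 | triisopropylsilyl chloride | CC(C)[Si](Cl)(C(C)C)C(C)C | starting material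
3 | 3-methoxy-4-(triisopropylsilyloxy)benzaldehyde | COc1cc(C=O)ccc1O[Si](C(C)C)(C(C)C)C(C)C | intermediate
4 | [3-methoxy-4-(triisopropylsilyloxy)phenyl]methanol | COc1cc(CO)ccc1O[Si](C(C)C)(C(C)C)C(C)C | intermediate
5 | 5-iodovanillin | COc1cc(C=O)cc(I)c1O | starting material
6 | 3-iodo-5-methoxy-4-{[3-methoxy-4-(triisopropylsilyloxy)phenyl]methoxy}benzaldehyde | COc1cc(C=O)cc(I)c1OCc1ccc(O[Si](C(C)C)(C(C)C)C(C)C)c(OC)c1 | intermediate
7 | ethyl diazoacetate | CCOC(=O)C=[N+]=[N-] | starting material
8 | ethyl 2-diazo-2-[5-formyl-3-methoxy-2-{[3-methoxy-4-(triisopropylsilyloxy)phenyl]methoxy}phenyl]acetate | CCOC(=O)C(=[N+]=[N-])c1cc(C=O)cc(OC)c1OCc1ccc(O[Si](C(C)C)(C(C)C)C(C)C)c(OC)c1 | intermediate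
9 | ethyl (2R,3S)-cis-5-formyl-7-methoxy-2-[3-methoxy-4-(triisopropylsilyloxy)phenyl]-2,3-dihydrobenzofuran-3-carboxylate | COc1cc([C@@H]2Oc3c(OC)cc(C=O)cc3[C@@H]2C(=O)OCC)ccc1O[Si](C(C)C)(C(C)C)C(C)C | intermediate
10 | ethyl (2R,3R)-trans-5-formyl-7-methoxy-2-[3-methoxy-4-(triisopropylsilyloxy)phenyl]-2,3-dihydrobenzofuran-3-carboxylate | COc1cc([C@@H]2Oc3c(OC)cc(C=O)cc3[C@H]2C(=O)OCC)ccc1O[Si](C(C)C)(C(C)C)C(C)C | intermediate
11 | malonic acid | OC(=O)CC(=O)O | starting material
12 | (E)-3-[(2R,3R)-3-(ethoxycarbonyl)-7-methoxy-2-[3-methoxy-4-(triisopropylsilyloxy)phenyl]-2,3-dihydrobenzofuran-5-yl]prop-2-enoic acid | COc1cc([C@@H]2Oc3c(OC)cc(/C=C/C(=O)O)cc3[C@H]2C(=O)OCC)ccc1O[Si](C(C)C)(C(C)C)C(C)C | intermediate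
13 | (E)-3-[(2R,3S)-3-(hydroxymethyl)-7-methoxy-2-[3-methoxy-4-(triisopropylsilyloxy)phenyl]-2,3-dihydrobenzofuran-5-yl]prop-2-enoic acid | COc1cc([C@@H]2Oc3c(OC)cc(/C=C/C(=O)O)cc3[C@H]2CO)ccc1O[Si](C(C)C)(C(C)C)C(C)C | intermediate
14 | (E)-3-[(2R,3S)-2-(4-hydroxy-3-methoxyphenyl)-3-(hydroxymethyl)-7-methoxy-2,3-dihydrobenzofuran-5-yl]prop-2-enoic acid | COc1cc([C@@H]2Oc3c(OC)cc(/C=C/C(=O)O)cc3[C@H]2CO)ccc1O | target

## Summary

Total step count: 9.
Longest linear sequence: 9 steps (vanillin → 14); 5-iodovanillin enters at step 3.

Three steps most likely to fail, with fallbacks: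

1. **Step 5 (Rh C–H insertion).** Risks are insufficient ee, the free aldehyde intercepting the carbene, and the catalyst sense being opposite to that assumed. Fallback: move from catalyst control to auxiliary control. Couple 6 in step 4 with the diazoacetate of a chiral alcohol (lactamide or pantolactone type) and run the insertion with a matched Rh(II) catalyst, which gives the trans ring directly. Combine this with masking the CHO as its dimethyl acetal; the auxiliary is then removed reductively in the ester → CH2OH step.

2. **Step 4 (Pd/diazo coupling on an ortho-alkoxy, hindered aryl iodide).** Risks are low conversion and diazo decomposition. Fallback: build the diazo ester in two stages. Protect the CHO of 6 as the dimethyl acetal, carry out a Pd-catalysed Negishi–Reformatsky arylation with BrZnCH2CO2Et to the arylacetate, then Regitz diazo transfer (p-ABSA, DBU). The acetal is carried through the Rh step and hydrolysed on work-up.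

3. **Step 8 (ester reduction beside the cinnamic acid).** Risks are an insoluble carboxylate, a sluggish hindered ester, or partial acid reduction. Fallback: reorder the end-game. Reduce 10 with LiBH4 to the diol (CHO and ester both reduced), reoxidise only the benzylic alcohol with MnO2 to the aldehyde, then run the Knoevenagel–Doebner and TBAF steps. This is one step longer, with no competing carbonyl in the reduction.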